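**Retrosynthetic overview**
1. 15 ⇒ 14 (two O-benzyl ethers) ⇒ 11 (C5 carries a temporary menthyloxy group) ⇒ 10 (the benzylic carbon on C4 carries two temporary phenylthio groups).
2. 10 ⇒ three pieces in one flask. The bond from the ring A benzylic carbon to C4 comes from conjugate addition of lithiated dithioacetal 8 to butenolide 7. The bond from C3 to the ring B CH2 comes from benzylation of the resulting enolate with bromide 4.
3. Enabling feature: in the γ-butyrolactone ring (O1, C2, C3, C4, C5) the adjacent trans stereocentres C4 and C3 sit β and α to the C2 carbonyl, so a C3=C4 butenolide accepts at C4 and then donates at C3. C5 is a plain OCH2 that can carry a removable alkoxy stereo-director. The CH2 on C4 is benzylic to ring A and can be raised to the aldehyde level as an anion-stabilising dithioacetal.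
4. Ring order: rings A and B are bought. The lactone ring comes ready-made from 5, stays closed through the key step, and is opened and re-closed once (step 6) when C5 is reduced to CH2.

Key step: step 4

Remark: the lactone is numbered O1, C2 (C=O), C3, C4, C5. Ring A is the 3-hydroxy-4-methoxyphenyl ring and ring B the 4-hydroxy-3-methoxyphenyl ring. Compounds 1, 3, 5 and 6 are taken as catalogue chemicals.

Step 1
Reactants: 1 3-(benzyloxy)-4-methoxybenzaldehyde
Product: 2 3-(benzyloxy)-4-methoxybenzaldehyde bis(phenylthio)acetal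
Conditions: PhSH (2.2 equiv), p-TsOH·H2O (5 mol %), toluene, Dean–Stark, reflux
Reagents that add atoms: thiophenol, Sc1ccccc1
Why: Acid-catalysed dithioacetalisation of an electron-rich aromatic aldehyde is driven by azeotropic removal of water, and the aryl benzyl and methyl ethers are inert to catalytic sulfonic acid.

Step 2
Reactants: 3 [4-(benzyloxy)-3-methoxyphenyl]methanol
Product: 4 4-(benzyloxy)-3-methoxybenzyl bromide
Conditions: PBr3 (0.4 equiv), Et2O, 0 °C; used at once without chromatography
Reagents that add atoms: phosphorus tribromide, BrP(Br)Br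
Why: Bromination of an activated benzylic alcohol through its phosphite ester is fast at 0 °C and leaves the aryl ethers untouched.

Step 3
Reactants: 5 5-hydroxy-2(5H)-furanone (racemic); 6 (1R,2S,5R)-(−)-menthol
Product: 7 (5R)-5-[(1R,2S,5R)-menthyloxy]-2(5H)-furanone
Conditions: neat, 100 °C (−H2O); crystallisation from petroleum ether; mother liquors re-equilibrated (cat. p-TsOH·H2O) and recrystallised
Reagents that add atoms: none
Why: Acetalisation of the cyclic hemiacetal gives both C5 epimers, which interconvert under acid while the (5R) epimer crystallises, so C5 is set by a crystallisation-induced diastereomer transformation under control of the menthyl group.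

Step 4
Reactants: 2 3-(benzyloxy)-4-methoxybenzaldehyde bis(phenylthio)acetal; 7 (5R)-5-[(1R,2S,5R)-menthyloxy]-2(5H)-furanone; 4 4-(benzyloxy)-3-methoxybenzyl bromide
Product: 10 (3R,4R,5R)-3-(4-benzyloxy-3-methoxybenzyl)-4-[(3-benzyloxy-4-methoxyphenyl)bis(phenylthio)methyl]-5-[(1R,2S,5R)-menthyloxy]dihydrofuran-2(3H)-one, via lithiated dithioacetal 8 (not isolated), via lithium enolate 9 (not isolated)
Conditions: 2, n-BuLi (1.05 equiv), THF, −78 °C; 7, −78 °C; then 4 (1.2 equiv), DMPU, −78 °C → rt; aq NH4Cl
Reagents that add atoms: n-butyllithium, [Li]CCCC (supplies only the lithium of 8 and 9; none of its atoms stays in 10)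
Why: n-BuLi removes the benzylic proton of 2, which is acidified by two sulfur atoms and ring A, and the soft carbanion 8 adds in a Michael fashion to C4 of butenolide 7; the lithium enolate 9 so formed is then benzylated at C3 by SN2 attack on bromide 4, so that both exocyclic C–C bonds of the lactone core and both stereocentres of the target arise in one flask from three simple pieces. The closest known reaction type is the tandem conjugate addition–enolate alkylation of lithiated aryl dithioacetals on 2(5H)-furanones and their 5-alkoxy derivatives, a standard entry to dibenzylbutyrolactone lignans. No ring is closed, as the lactone ring of 7 is carried through intact. C4 is controlled by the C5 menthyloxy group, which shields one face of the flat butenolide so that 8 enters anti to it (4,5-trans), and C3 is controlled by the very large new C4 substituent, which forces 4 onto the opposite face of the enolate (3,4-trans). The step needs 1,4- over 1,2-addition, secured by the delocalised and hindered bis(phenylthio) carbanion at low temperature, and C-monoalkylation without retro-Michael cleavage, secured by the reactive benzylic bromide, the DMPU-loosened lithium enolate and the crowding at the tertiary C3 of 10 that blocks a second deprotonation.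

Step 5
Reactants: 10 (3R,4R,5R)-3-(4-benzyloxy-3-methoxybenzyl)-4-[(3-benzyloxy-4-methoxyphenyl)bis(phenylthio)methyl]-5-[(1R,2S,5R)-menthyloxy]dihydrofuran-2(3H)-one
Product: 11 (3R,4R,5R)-3-(4-benzyloxy-3-methoxybenzyl)-4-(3-benzyloxy-4-methoxybenzyl)-5-[(1R,2S,5R)-menthyloxy]dihydrofuran-2(3H)-one
Conditions: Raney Ni (W-2, washed neutral, excess), EtOH–THF, rt
Reagents that add atoms: none
Why: Mozingo-type desulfurisation cleaves the weak benzylic C–S bonds at room temperature without touching the lactone acetal or any stereocentre, and any benzyl ether lost on the way would be harmless because both are removed in step 7.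

Step 6
Reactants: 11 (3R,4R,5R)-3-(4-benzyloxy-3-methoxybenzyl)-4-(3-benzyloxy-4-methoxybenzyl)-5-[(1R,2S,5R)-menthyloxy]dihydrofuran-2(3H)-one
Product: 14 (3R,4R)-3-(4-benzyloxy-3-methoxybenzyl)-4-(3-benzyloxy-4-methoxybenzyl)dihydrofuran-2(3H)-one, via potassium formyl carboxylate 12 (not isolated), via potassium hydroxy carboxylate 13 (not isolated)
Conditions: KOH (5 equiv), NaBH4 (3 equiv), EtOH–H2O, rt; then 2 M HCl to pH 1, rt
Reagents that add atoms: potassium hydroxide, [K+].[OH-] (potassium and one carboxylate oxygen of 12 and 13; one carboxyl oxygen leaves again as water on lactonisation)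
Why: Saponification of the pseudo-ester releases menthol and unmasks C5 as an aldehyde that NaBH4, already present, should reduce faster than it can enolise, and acidification closes the γ-hydroxy acid by 5-exo-trig lactonisation onto the original C2 carboxyl, so regiochemistry and both stereocentres are kept.

Step 7
Reactants: 14 (3R,4R)-3-(4-benzyloxy-3-methoxybenzyl)-4-(3-benzyloxy-4-methoxybenzyl)dihydrofuran-2(3H)-one
Product: 15 (3R,4R)-3-(4-hydroxy-3-methoxybenzyl)-4-(3-hydroxy-4-methoxybenzyl)dihydrofuran-2(3H)-one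
Conditions: H2 (1 atm), 10% Pd/C, EtOAc–EtOH, rt
Reagents that add atoms: none
Why: Catalytic hydrogenolysis of the two aryl benzyl ethers under neutral conditions frees both phenols and leaves the lactone, the methyl ethers and the thermodynamically preferred trans C3/C4 pair unchanged.

**Compound list**
1 | 3-(benzyloxy)-4-methoxybenzaldehyde | COc1ccc(C=O)cc1OCc1ccccc1 | starting material
2 | 3-(benzyloxy)-4-methoxybenzaldehyde bis(phenylthio)acetal | COc1ccc(cc1OCc1ccccc1)C(Sc1ccccc1)Sc1ccccc1 | intermediate
3 | [4-(benzyloxy)-3-methoxyphenyl]methanol | COc1cc(CO)ccc1OCc1ccccc1 | starting material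
4 | 4-(benzyloxy)-3-methoxybenzyl bromide | COc1cc(CBr)ccc1OCc1ccccc1 | intermediate
5 | 5-hydroxy-2(5H)-furanone (racemic) | OC1OC(=O)C=C1 | starting material
6 | (1R,2S,5R)-(−)-menthol | CC(C)[C@@H]1CC[C@@H](C)C[C@H]1O | starting material
7 | (5R)-5-[(1R,2S,5R)-menthyloxy]-2(5H)-furanone | O=C1C=C[C@H](O[C@@H]2C[C@H](C)CC[C@H]2C(C)C)O1 | intermediate
8 | [(3-benzyloxy-4-methoxyphenyl)bis(phenylthio)methyl]lithium | [Li]C(Sc1ccccc1)(Sc1ccccc1)c1ccc(OC)c(OCc2ccccc2)c1 | intermediate
9 | lithium enolate of (4R,5R)-4-[(3-benzyloxy-4-methoxyphenyl)bis(phenylthio)methyl]-5-menthyloxydihydrofuran-2(3H)-one | COc1ccc(cc1OCc1ccccc1)C(Sc1ccccc1)(Sc1ccccc1)[C@H]1[C@H](O[C@@H]2C[C@H](C)CC[C@H]2C(C)C)OC(O[Li])=C1 | intermediate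
10 | (3R,4R,5R)-3-(4-benzyloxy-3-methoxybenzyl)-4-[(3-benzyloxy-4-methoxyphenyl)bis(phenylthio)methyl]-5-[(1R,2S,5R)-menthyloxy]dihydrofuran-2(3H)-one | COc1ccc(cc1OCc1ccccc1)C(Sc1ccccc1)(Sc1ccccc1)[C@H]1[C@H](O[C@@H]2C[C@H](C)CC[C@H]2C(C)C)OC(=O)[C@@H]1Cc1ccc(OCc2ccccc2)c(OC)c1 | intermediate
11 | (3R,4R,5R)-3-(4-benzyloxy-3-methoxybenzyl)-4-(3-benzyloxy-4-methoxybenzyl)-5-[(1R,2S,5R)-menthyloxy]dihydrofuran-2(3H)-one | COc1ccc(C[C@H]2[C@H](O[C@@H]3C[C@H](C)CC[C@H]3C(C)C)OC(=O)[C@@H]2Cc2ccc(OCc3ccccc3)c(OC)c2)cc1OCc1ccccc1 | intermediate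
12 | potassium (2R,3R)-2-(4-benzyloxy-3-methoxybenzyl)-3-(3-benzyloxy-4-methoxybenzyl)-4-oxobutanoate | COc1ccc(C[C@@H](C=O)[C@H](C(=O)[O-])Cc2ccc(OCc3ccccc3)c(OC)c2)cc1OCc1ccccc1.[K+] | intermediate
13 | potassium (2R,3R)-2-(4-benzyloxy-3-methoxybenzyl)-3-(3-benzyloxy-4-methoxybenzyl)-4-hydroxybutanoate | COc1ccc(C[C@@H](CO)[C@H](C(=O)[O-])Cc2ccc(OCc3ccccc3)c(OC)c2)cc1OCc1ccccc1.[K+] | intermediate
14 | (3R,4R)-3-(4-benzyloxy-3-methoxybenzyl)-4-(3-benzyloxy-4-methoxybenzyl)dihydrofuran-2(3H)-one | COc1ccc(C[C@H]2COC(=O)[C@@H]2Cc2ccc(OCc3ccccc3)c(OC)c2)cc1OCc1ccccc1 | intermediate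
15 | (3R,4R)-3-(4-hydroxy-3-methoxybenzyl)-4-(3-hydroxy-4-methoxybenzyl)dihydrofuran-2(3H)-one | COc1ccc(C[C@H]2COC(=O)[C@@H]2Cc2ccc(O)c(OC)c2)cc1O | target

Total step count: 7. Longest linear sequence: 5 steps (1, 4, 5, 6, 7). The branch through step 3 is equally long.

**Steps most likely to fail**

Step 4. The second bond formation may lag. Benzylation of the crowded enolate next to the bis(phenylthio)methyl group can be slower than proton transfer or retro-Michael cleavage on warming, and the labile bromide can decompose in the meantime. The fallback sets out from 2 and 7 and comes back at 11. The same conjugate addition is run, but the enolate is quenched with aq NH4Cl at −78 °C to give the conjugate adduct (4R,5R)-4-[(3-benzyloxy-4-methoxyphenyl)bis(phenylthio)methyl]-5-[(1R,2S,5R)-menthyloxy]dihydrofuran-2(3H)-one F1. Raney Ni in EtOH–THF then removes the sulfur to give (4R,5R)-4-(3-benzyloxy-4-methoxybenzyl)-5-[(1R,2S,5R)-menthyloxy]dihydrofuran-2(3H)-one F2. The enolate of F2 is far less hindered and has no stabilised carbanion to expel. It is formed with LiN(SiMe3)2 in THF at −78 °C and benzylated with 4 anti to the C4 benzyl group, which gives 11.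

Step 6. Configuration at C4 may be lost if the transient aldehyde enolises in strong base before hydride arrives, or the hindered pseudo-ester may open only sluggishly. The fallback sets out from 11 and comes back at 14. The acetal is cleaved under acid instead (2 M HCl, 1,4-dioxane, 60 °C) to the cyclic pseudo-acid (3R,4R)-3-(4-benzyloxy-3-methoxybenzyl)-4-(3-benzyloxy-4-methoxybenzyl)-5-hydroxydihydrofuran-2(3H)-one F3, as a mixture of C5 epimers. F3 is reduced through its ring-chain tautomer with NaBH4 in EtOH at 0 °C without added hydroxide, and acidification closes 14.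

Step 5. Benzyl ethers may be partly hydrogenolysed on the nickel surface, or the second sulfur may be removed incompletely, which would give hard-to-separate mixtures. The fallback sets out from 10 and comes back at 15. The sulfur is kept until the end. Compound 10 is treated with KOH/NaBH4 and then HCl as in step 6 to give (3R,4R)-3-(4-benzyloxy-3-methoxybenzyl)-4-[(3-benzyloxy-4-methoxyphenyl)bis(phenylthio)methyl]dihydrofuran-2(3H)-one F4. A single treatment with excess Raney Ni under H2 in refluxing EtOH then removes both phenylthio groups and both benzyl ethers on purpose, giving 15 directly.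

**Further compounds**
F1 | step 4 | (4R,5R)-4-[(3-benzyloxy-4-methoxyphenyl)bis(phenylthio)methyl]-5-[(1R,2S,5R)-menthyloxy]dihydrofuran-2(3H)-one | COc1ccc(cc1OCc1ccccc1)C(Sc1ccccc1)(Sc1ccccc1)[C@H]1[C@H](O[C@@H]2C[C@H](C)CC[C@H]2C(C)C)OC(=O)C1
F2 | step 4 | (4R,5R)-4-(3-benzyloxy-4-methoxybenzyl)-5-[(1R,2S,5R)-menthyloxy]dihydrofuran-2(3H)-one | COc1ccc(C[C@H]2[C@H](O[C@@H]3C[C@H](C)CC[C@H]3C(C)C)OC(=O)C2)cc1OCc1ccccc1
F3 | step 6 | (3R,4R)-3-(4-benzyloxy-3-methoxybenzyl)-4-(3-benzyloxy-4-methoxybenzyl)-5-hydroxydihydrofuran-2(3H)-one (C5 epimers) | COc1ccc(C[C@H]2C(O)OC(=O)[C@@H]2Cc2ccc(OCc3ccccc3)c(OC)c2)cc1OCc1ccccc1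
F4 | step 5 | (3R,4R)-3-(4-benzyloxy-3-methoxybenzyl)-4-[(3-benzyloxy-4-methoxyphenyl)bis(phenylthio)methyl]dihydrofuran-2(3H)-one | COc1ccc(cc1OCc1ccccc1)C(Sc1ccccc1)(Sc1ccccc1)[C@H]1COC(=O)[C@@H]1Cc1ccc(OCc2ccccc2)c(OC)c1
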